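**Retrosynthetic overview**
1. Irisjaponin A 15 should come from its 5,7-bis(MOM) ether 14 by acid methanolysis. Rings A and B are bought as benzene rings, and ring C is the only ring formed.
2. The strategy rests on ring A. O1 (on C8a) and the carbonyl carbon C4 (on C4a) sit on adjacent carbons, with C8–H beside C8a and the C5 oxygen beside C4a. This is the pattern that an aryne with an alkoxy group next to the triple bond delivers when a nucleophile and an electrophile add across it.
3. Ring C of 14 is therefore cut at O1–C8a and C4–C4a into aryne 13 (from ortho-silylaryl triflate 8) and the enolate of formyl arylacetate 12, which carries C2, C3, C4 and ring B.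
4. 8 derives from 2-methoxyresorcinol 1 by MOM protection, iridium-catalysed C–H borylation/oxidation to the symmetric phenol 4, bromination, and retro-Brook silyl shift with triflation.
5. 12 derives from 1,2,3,4-tetramethoxybenzene 9 by bromination, palladium-catalysed coupling with a Reformatsky reagent, and Claisen formylation.

Key step: step 8

Remark 1: the two ring A phenols are carried as methoxymethyl ethers, not benzyl ethers, because the sterically governed iridium C–H borylation of step 2 would also attack the open meta and para C–H bonds of benzyl phenyl rings; MOM ethers have no aryl C–H, tolerate n-BuLi and fluoride, and exert the same inductive effect on the aryne.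
Remark 2: compound 12 is drawn as its (Z)-enol; it is expected to be an enol/aldehyde tautomer mixture that converges on one cesium enolate under the conditions of step 8.

**Route**

Step 1
Reactants: 1 2-methoxyresorcinol
Product: 2 2-methoxy-1,3-bis(methoxymethoxy)benzene
Conditions: NaH (2.4 equiv), MOMCl (2.4 equiv), DMF, 0 °C → rt
Reagents that add atoms: chloromethyl methyl ether, COCCl
Why: Double O-alkylation of the sodium phenoxides by the reactive α-chloro ether (Williamson-type acetal formation) should go cleanly because no other nucleophilic site is present.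

Step 2
Reactants: 2 2-methoxy-1,3-bis(methoxymethoxy)benzene
Product: 4 4-methoxy-3,5-bis(methoxymethoxy)phenol, via aryl pinacol boronate 3 (not isolated)
Conditions: [Ir(OMe)(cod)]2 (1.5 mol%), 4,4'-di-tert-butyl-2,2'-bipyridine (3 mol%), B2pin2 (1.0 equiv), THF, 80 °C; then 30% aq. H2O2, aq. NaOH, THF, 0 °C → rt
Reagents that add atoms: bis(pinacolato)diboron, CC1(C)OB(OC1(C)C)B1OC(C)(C)C(C)(C)O1 (boron held only in 3); hydrogen peroxide, OO
Why: Iridium-catalysed aromatic C–H borylation is sterically governed and should take only C5–H of 2, the one C–H without an ortho substituent, and the C–B bond is then converted into C–O by the peroxide-induced 1,2-aryl shift (borylation–oxidation sequence).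

Step 3
Reactants: 4 4-methoxy-3,5-bis(methoxymethoxy)phenol
Product: 5 2-bromo-4-methoxy-3,5-bis(methoxymethoxy)phenol
Conditions: NBS (1.0 equiv), CH2Cl2, −78 → −20 °C, dark
Reagents that add atoms: N-bromosuccinimide, O=C1CCC(=O)N1Br
Why: Electrophilic aromatic bromination ortho to the free phenol should give one monobromide because the two ortho positions are equivalent by symmetry, and one equivalent of NBS at low temperature should limit dibromination and quinone formation.

Step 4
Reactants: 5 2-bromo-4-methoxy-3,5-bis(methoxymethoxy)phenol
Product: 8 4-methoxy-3,5-bis(methoxymethoxy)-2-(trimethylsilyl)phenyl trifluoromethanesulfonate, via aryl trimethylsilyl ether 6 (not isolated), via lithium 2-silylphenoxide 7 (not isolated)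
Conditions: HMDS, THF, 65 °C, then evaporation; n-BuLi (1.1 equiv), THF, −78 °C; Tf2O (1.2 equiv), −78 °C → rt
Reagents that add atoms: hexamethyldisilazane, C[Si](C)(C)N[Si](C)(C)C; n-butyllithium, [Li]CCCC (lithium held only in 7); trifluoromethanesulfonic anhydride, O=S(=O)(OS(=O)(=O)C(F)(F)F)C(F)(F)F
Why: O-Silylation, bromine–lithium exchange and retro-Brook 1,3-shift of silicon from oxygen to the lithiated carbon should give the ortho-silyl phenoxide, which is O-triflated in the same flask; at −78 °C the exchange is faster than ortho-lithiation beside the MOM groups.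

Step 5
Reactants: 9 1,2,3,4-tetramethoxybenzene
Product: 10 1-bromo-2,3,4,5-tetramethoxybenzene
Conditions: NBS (1.05 equiv), MeCN, 0 °C → rt
Reagents that add atoms: N-bromosuccinimide, O=C1CCC(=O)N1Br
Why: Electrophilic aromatic bromination of an activated arene with NBS in acetonitrile should give a single bromide, since the two free positions of 9 are equivalent and the first bromine deactivates the ring towards a second.

Step 6
Reactants: 10 1-bromo-2,3,4,5-tetramethoxybenzene
Product: 11 methyl 2-(2,3,4,5-tetramethoxyphenyl)acetate
Conditions: BrZnCH2CO2Me (1.5 equiv, from BrCH2CO2Me, Zn dust, cat. TMSCl, THF), Pd2(dba)3 (2 mol%), XPhos (8 mol%), THF, 65 °C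
Reagents that add atoms: methyl bromoacetate, COC(=O)CBr (used as its zinc enolate made with Zn dust)
Why: Palladium-catalysed Negishi-type coupling of an aryl bromide with a Reformatsky zinc enolate (ester α-arylation) should work because the bulky biaryl phosphine promotes oxidative addition to the electron-rich ortho-substituted bromide and the mild zinc enolate resists Claisen self-condensation.

Step 7
Reactants: 11 methyl 2-(2,3,4,5-tetramethoxyphenyl)acetate
Product: 12 methyl (Z)-3-hydroxy-2-(2,3,4,5-tetramethoxyphenyl)acrylate
Conditions: HCO2Me (5 equiv), NaH (2.5 equiv), THF, 0 °C → rt; 1 M HCl work-up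
Reagents that add atoms: methyl formate, COC=O
Why: Crossed Claisen condensation (C-formylation) of the ester enolate with non-enolisable methyl formate is driven by deprotonation of the acidic formyl ester, which after acidification should be obtained as its hydrogen-bonded enol.

Step 8
Reactants: 8 4-methoxy-3,5-bis(methoxymethoxy)-2-(trimethylsilyl)phenyl trifluoromethanesulfonate; 12 methyl (Z)-3-hydroxy-2-(2,3,4,5-tetramethoxyphenyl)acrylate
Product: 14 6-methoxy-5,7-bis(methoxymethoxy)-3-(2,3,4,5-tetramethoxyphenyl)-4H-chromen-4-one, via aryne 13 (not isolated)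
Conditions: CsF (4 equiv), THF, 65 °C, 8 (1.5 equiv) added slowly
Reagents that add atoms: none
Why: Proposed new method: fluoride attacks silicon of 8 and triflate leaves to give aryne 13, the cesium enolate of 12 adds through its formyl-derived oxygen to the aryne carbon remote from the C5 MOM-oxy group (future C8a), the aryl anion that appears at C4a beside that oxygen adds to the cis methyl ester, and loss of methoxide gives the 4-pyranone. The closest known reactions are the fluoride-mediated annulation of arynes with methyl salicylates to xanthones (O-arylation then acyl capture) and the aryne acyl-alkylation of β-dicarbonyl compounds. Ring C is closed by intermolecular O1–C8a bond formation followed by a 6-exo-trig addition–elimination of the aryl anion at the ester carbonyl (C4–C4a). No stereocentre is formed. The step needs oxygen instead of carbon arylation of the ambident enolate, one orientation on the aryne and the Z enolate geometry: the α-carbon is fully substituted and shielded by the ortho-methoxylated aryl group, the σ-withdrawing oxygen at C5 distorts the aryne so that the nucleophile adds at the far carbon and the charge lands beside oxygen, and cesium chelation between the two enolate oxygens holds the reacting oxygen cis to the ester. THF is chosen over acetonitrile so that the aryl anion is not protonated before it reaches the ester.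

Step 9
Reactants: 14 6-methoxy-5,7-bis(methoxymethoxy)-3-(2,3,4,5-tetramethoxyphenyl)-4H-chromen-4-one
Product: 15 Irisjaponin A, 5,7-dihydroxy-6-methoxy-3-(2,3,4,5-tetramethoxyphenyl)-4H-chromen-4-one
Conditions: 3 M HCl, MeOH/THF, 50 °C
Reagents that add atoms: none
Why: Acid-catalysed methanolysis of the two MOM acetals (acetal exchange) should release both phenols, while the aryl methyl ethers and the chromone are inert to dilute HCl in methanol.

**Compound list**
1 | 2-methoxyresorcinol | COc1c(O)cccc1O | starting material
2 | 2-methoxy-1,3-bis(methoxymethoxy)benzene | COCOc1cccc(OCOC)c1OC | intermediate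
3 | 2-[4-methoxy-3,5-bis(methoxymethoxy)phenyl]-4,4,5,5-tetramethyl-1,3,2-dioxaborolane | COCOc1cc(B2OC(C)(C)C(C)(C)O2)cc(OCOC)c1OC | intermediate
4 | 4-methoxy-3,5-bis(methoxymethoxy)phenol | COCOc1cc(O)cc(OCOC)c1OC | intermediate
5 | 2-bromo-4-methoxy-3,5-bis(methoxymethoxy)phenol | Oc1cc(OCOC)c(OC)c(OCOC)c1Br | intermediate
6 | [2-bromo-4-methoxy-3,5-bis(methoxymethoxy)phenoxy]trimethylsilane | C[Si](C)(C)Oc1cc(OCOC)c(OC)c(OCOC)c1Br | intermediate
7 | lithium 4-methoxy-3,5-bis(methoxymethoxy)-2-(trimethylsilyl)phenoxide | [Li+].[O-]c1cc(OCOC)c(OC)c(OCOC)c1[Si](C)(C)C | intermediate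
8 | 4-methoxy-3,5-bis(methoxymethoxy)-2-(trimethylsilyl)phenyl trifluoromethanesulfonate | O=S(=O)(Oc1cc(OCOC)c(OC)c(OCOC)c1[Si](C)(C)C)C(F)(F)F | intermediate
9 | 1,2,3,4-tetramethoxybenzene | COc1ccc(OC)c(OC)c1OC | starting material
10 | 1-bromo-2,3,4,5-tetramethoxybenzene | COc1cc(Br)c(OC)c(OC)c1OC | intermediate
11 | methyl 2-(2,3,4,5-tetramethoxyphenyl)acetate | COC(=O)Cc1cc(OC)c(OC)c(OC)c1OC | intermediate
12 | methyl (Z)-3-hydroxy-2-(2,3,4,5-tetramethoxyphenyl)acrylate | COC(=O)/C(=C\O)c1cc(OC)c(OC)c(OC)c1OC | intermediate
13 | 4-methoxy-3,5-bis(methoxymethoxy)-1,2-didehydrobenzene (aryne) | COCOC1=CC#CC(OCOC)=C1OC | intermediate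
14 | 6-methoxy-5,7-bis(methoxymethoxy)-3-(2,3,4,5-tetramethoxyphenyl)-4H-chromen-4-one | COc1cc(-c2coc3cc(OCOC)c(OC)c(OCOC)c3c2=O)c(OC)c(OC)c1OC | intermediate
15 | Irisjaponin A | COc1cc(-c2coc3cc(O)c(OC)c(O)c3c2=O)c(OC)c(OC)c1OC | target

**Step count**
Total: 9 steps. Longest linear sequence: 6 steps (steps 1, 2, 3, 4, 8, 9, from 1).

**Steps most likely to fail**

1. Step 8 (proposed new method). The enolate may be arylated at carbon and then fragment through its formyl group (acyl-alkylation pathway). The aryl anion may be protonated before it closes onto the ester, or the cis enolate geometry may be lost; either would leave open-chain aryl enol ethers. Addition in the reverse orientation on the aryne would give the 8-oxygenated isomer.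
Fallback (known deoxybenzoin chemistry), setting out from 11 and 5 and returning at 14:
- 11 is converted with MeNH(OMe)·HCl and i-PrMgCl (THF, −20 °C) into the Weinreb amide N-methoxy-N-methyl-2-(2,3,4,5-tetramethoxyphenyl)acetamide F1.
- 5 is benzylated (BnBr, K2CO3, DMF) to 1-(benzyloxy)-2-bromo-4-methoxy-3,5-bis(methoxymethoxy)benzene F2.
- Bromine–lithium exchange on F2 (n-BuLi, THF, −78 °C) and addition to F1 should give the deoxybenzoin 1-[2-(benzyloxy)-5-methoxy-4,6-bis(methoxymethoxy)phenyl]-2-(2,3,4,5-tetramethoxyphenyl)ethan-1-one F3.
- Hydrogenolysis (H2, Pd/C, EtOAc) frees the single ortho phenol to give 1-[2-hydroxy-5-methoxy-4,6-bis(methoxymethoxy)phenyl]-2-(2,3,4,5-tetramethoxyphenyl)ethan-1-one F4.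
- Condensation of F4 with DMF dimethyl acetal (toluene, 90 °C) inserts C2 and closes ring C to 14. Only one ortho oxygen is free in F4, so the direction of ring closure is fixed.

2. Step 3. The very electron-rich para-alkoxyphenol may be brominated twice or oxidised to a quinone, and an impure bromide would in turn cause protonation instead of silyl migration in step 4.
Fallback (carbamate-directed ortho-lithiation), setting out from 4 and returning at 8, bypassing steps 3 and 4:
- 4 is treated with isopropyl isocyanate (cat. Et3N, CH2Cl2) to give 4-methoxy-3,5-bis(methoxymethoxy)phenyl N-isopropylcarbamate F5.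
- In-situ N-silylation (TBSOTf, TMEDA, Et2O), ortho-lithiation (n-BuLi, −78 °C), TMSCl quench and mild aqueous work-up should give 4-methoxy-3,5-bis(methoxymethoxy)-2-(trimethylsilyl)phenyl N-isopropylcarbamate F6. Both ortho sites are equivalent.
- DBU and Et2NH (MeCN, 40 °C) cleave the carbamate to 4-methoxy-3,5-bis(methoxymethoxy)-2-(trimethylsilyl)phenol F7, which is triflated in the same pot with PhNTf2 to give 8.

3. Step 6. Oxidative addition to the electron-rich ortho-substituted bromide may be slow, so that the zinc enolate is consumed by self-condensation or protonation and hydrodebromination competes.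
Fallback (no palladium, no bromide), setting out from 9 and returning at 11, bypassing steps 5 and 6:
- Friedel–Crafts acetylation of 9 with the mixed anhydride from AcOH and (CF3CO)2O (rt, no Lewis acid, to avoid ortho-demethylation) should give 1-(2,3,4,5-tetramethoxyphenyl)ethan-1-one F8.
- Oxidative 1,2-aryl shift of the derived enol ether with PhI(OAc)2, HC(OMe)3 and H2SO4 in MeOH should give the methyl arylacetate 11.

**Further compounds**
F1 | step 8 | N-methoxy-N-methyl-2-(2,3,4,5-tetramethoxyphenyl)acetamide | CON(C)C(=O)Cc1cc(OC)c(OC)c(OC)c1OC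
F2 | step 8 | 1-(benzyloxy)-2-bromo-4-methoxy-3,5-bis(methoxymethoxy)benzene | COCOc1cc(OCc2ccccc2)c(Br)c(OCOC)c1OC
F3 | step 8 | 1-[2-(benzyloxy)-5-methoxy-4,6-bis(methoxymethoxy)phenyl]-2-(2,3,4,5-tetramethoxyphenyl)ethan-1-one | COCOc1cc(OCc2ccccc2)c(C(=O)Cc2cc(OC)c(OC)c(OC)c2OC)c(OCOC)c1OC
F4 | step 8 | 1-[2-hydroxy-5-methoxy-4,6-bis(methoxymethoxy)phenyl]-2-(2,3,4,5-tetramethoxyphenyl)ethan-1-one | COCOc1cc(O)c(C(=O)Cc2cc(OC)c(OC)c(OC)c2OC)c(OCOC)c1OC
F5 | step 3 | 4-methoxy-3,5-bis(methoxymethoxy)phenyl N-isopropylcarbamate | CC(C)NC(=O)Oc1cc(OCOC)c(OC)c(OCOC)c1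
F6 | step 3 | 4-methoxy-3,5-bis(methoxymethoxy)-2-(trimethylsilyl)phenyl N-isopropylcarbamate | CC(C)NC(=O)Oc1cc(OCOC)c(OC)c(OCOC)c1[Si](C)(C)C
F7 | step 3 | 4-methoxy-3,5-bis(methoxymethoxy)-2-(trimethylsilyl)phenol | Oc1cc(OCOC)c(OC)c(OCOC)c1[Si](C)(C)C
F8 | step 6 | 1-(2,3,4,5-tetramethoxyphenyl)ethan-1-one | CC(=O)c1cc(OC)c(OC)c(OC)c1OC
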